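## Structural features

The target (C24H14O11) is a flat, achiral hexacycle with no stereocentre: a 3,5-dihydroxyphenoxy group (ring A) sits on a dibenzo-1,4-dioxin (rings B, C, D), and ring D is also the inner benzo ring of a dibenzofuran (rings D, E, F). Ring positions are written below with the number first and the ring letter second: 1A bears the ether oxygen and 3A, 5A the hydroxyls; 1B bears the oxygen to ring A, 2B and 4B hydroxyls, 3B is C–H, 5B and 6B (6B beside 1B) bear the dioxin oxygens; 1D and 6D bear the dioxin oxygens (6B–O–1D, 5B–O–6D), 2D (beside 1D) a hydroxyl, 3D is C–H, 4D bears the furan oxygen and 5D is bonded to 6F; 1F bears the furan oxygen, 2F and 4F are C–H, 3F and 5F bear hydroxyls. The fragile part is the set of seven free phenols on four electron-rich rings, two of them phloroglucinol rings (A and F), which oxidise easily in air and base, so the oxygens stay methylated until the last step. The real difficulty is the unsymmetrical dioxin: two diaryl ether bonds between carbons that each have two ortho substituents, to be made in one orientation only, on a ring B that carries five contiguous oxygens. The key step uses the 1,3,5-oxygen pattern of rings A and F: if the oxygens at 5A and 3F are left off, 5A–H and 3F–H are the only aryl C–H bonds of the molecule with a C–H on both sides (3B–H and 3D–H lie between two oxygens). The one C–H that sterics protect poorly is 2F–H, whose only ortho substituent is the furan oxygen tied back in ring E.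

## Logic of the disconnections

18 to 17: the five O–CH3 bonds are cut last. The heptaphenol is the least stable compound of the route, so it is unmasked in the final operation. The forward step must cleave aryl methyl ethers and leave diaryl ethers, the dioxin and the furan alone.

17 to 15: the two phenolic C–O bonds at 5A and 3F are cut back to C–H. This turns two phloroglucinol rings into mono-oxygenated rings that come from the simple partners 14 and 5 and are far less oxidisable through ten steps. The forward step needs site-selective C–H functionalisation at exactly these two positions. The design of 15 is tuned for it in three ways. Methyl is the only protecting group, so no protecting group brings in an unhindered C–H (a benzyl or aryl-silyl group would). The 5F oxygen stays a methyl ether, a strong donor para to 2F–H, and is not left free or silylated. All five ethers fall in one final step. The exposure at 2F remains and is treated under the uncertain steps.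

15 to 13 + 14: the 1B–O–aryl bond is cut with the oxygen left on ring B. Ring A then arrives as the plain aryl iodide 14, and the hindered partner is the phenol, which is the favourable polarity for copper. The forward step must arylate a phenol flanked by a methoxy group and a ring oxygen.

13 to 12: the dioxin bond 5B–O–6D is cut to a phenol and an aryl bromide. 12 has a mirror plane through 3B and 6B, so its two hydroxyls are equivalent and either one closes to the same dioxin. The orientation is therefore fixed only by where the bromine sits on ring D. The forward step must form a C–O bond at a bromide lying between an aryloxy group and the bay of the dibenzofuran.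

12 to 10: the two C–OH bonds at 1B and 5B are traced back to two formyl groups. The formyl groups first activate the fluoride of 2 and then become the two missing oxygens of ring B. The forward step needs aryl migration in a double Baeyer–Villiger oxidation, which the oxygen-rich ring favours.

10 to 9 + 2: the bond 6B–O–1D is cut. This is the most hindered ether of the molecule (four ortho substituents), and nucleophilic aromatic substitution copes with that better than metal catalysis. Because 2 is symmetrical, no regiochemical question arises on ring B. The forward step asks the phenoxide of 9 to displace a fluoride flanked by two formyl groups.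

2 to 1: one C–CHO bond is cut. The forward formylation must go beside fluorine and not between the two methoxy groups.

9 to 8: the C–Br bond at 6D is cut. The free 1D hydroxyl has a single open ortho position, which is 6D, so the phenol itself is the directing element. The forward step must keep bromine off the other electron-rich positions.

8 to 7: the O–benzyl bond is cut. The benzyl group keeps the 1D oxygen distinct from the methoxy groups during ring construction.

7 to 6: the furan C–O bond at 1F is cut to a phenol and an aryl fluoride. The forward step is an intramolecular fluoride displacement without extra activation.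

6 to 4 + 5: the biaryl bond 5D–6F is cut. Ring F comes from the boronic acid 5, which already carries the fluoride for the furan closure and the 5F oxygen.

4 to 3: the C–Br bond is cut. Bromination of 3 is directed ortho to the hydroxyl and para to the methoxy group.

## Other disconnections considered

Alternative 1: The cut runs through ring B itself, at the C–C bond 2B–3B. In the forward step the racemic cyclobutenone A2 is heated in toluene. The four-membered ring opens in a 4π electrocyclic step to a vinylketene, which closes by 6π electrocyclisation (ketene carbon to vinyl CH2) and tautomerises to the hydroquinone A1, with OEt at 4B and free hydroxyls at 2B and 5B.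
- In its favour: the whole oxygen pattern of the pentaoxygenated ring, including the two different aryloxy groups side by side, is fixed in A2 before the ring exists. The 5B hydroxyl emerges next to the brominated ring, so the later dioxin closure can go one way only. Rings A and F arrive fully oxygenated, so no late C–H functionalisation is needed; on the regiochemical certainty of ring F this plan is the better one.
- Against it here: A2 needs an unsymmetrical bis(aryloxy)cyclobutenedione and addition of the 1-ethoxyvinyl anion to one of two nearly identical vinylogous-ester carbonyls. Attack at the other carbonyl would exchange the places of ring A and the dibenzofuran. A1 is a hydroquinone and oxidises to the quinone easily. The trimethoxylated dibenzofuran must be brominated at 6D in the presence of a ring F that is more nucleophilic than in 8.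
- Comparison: on structure the two plans are equal, since both place bromine at 6D and close 5B–O–6D last. On mechanism a catalyst-free pericyclic cascade replaces the substitution and oxidation steps 7 and 8. On step economy they are about equal, because the squarate chemistry and an extra alkylation or dealkylation offset the steps saved.

Alternative 2: The cut removes two C–C bonds of ring F (1F–2F and 5F–6F). In the forward step the nitrofuran A4 is heated with the diene A5. A polar Diels–Alder reaction across the furan C2–C3 bond is followed by two eliminations and gives the dibenzofuranol A3, with the free hydroxyl at 5F and the methoxy group at 3F.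
- In its favour: ring F is built with both oxygens already in place. The polarised cycloaddition (nucleophilic diene terminus to the oxygen-bearing furan carbon) fixes their positions without ambiguity, so on ring F regiochemistry this plan is better than the chosen one. Nitro-substituted benzofurans are an established class of dienophiles.
- Against it here: A4 needs a nitro group on the furan β-carbon of a fully assembled polyether. Direct nitration would not go there, because benzofurans react at the α-carbon and rings A and B compete. The nitrofuran would have to be built from a ring D precursor, which lengthens the route. The cycloaddition has to dearomatise a furan in a crowded position next to the dioxin oxygen, and A5 is moisture-sensitive.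
- Comparison: this key step closes one ring and forms two skeletal bonds, where the chosen key step closes none. On step economy the chosen plan is expected to be shorter. The final deprotection is equal in kind (six methyl ethers against five).

Alternative 3: The cut is the biaryl bond 5D–6F. In the forward step zerovalent palladium from Pd(OAc)2 and tricyclohexylphosphine inserts into the 5D–Br bond of A7. Pivalate assists concerted metalation–deprotonation of an ortho C–H of the 3,5-dimethoxyphenoxy group on 4D, and reductive elimination closes the furan at carbon to give the heptamethyl ether A6.
- In its favour: the two ortho C–H bonds of that phenoxy group are equivalent, so only one product can form. On ring F regiochemistry this plan is better than the chosen one. Ring F comes from a cheap symmetric phenol, and the ring closure belongs to a well-studied class. The final deprotection is equal (one step, seven ethers instead of five).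
- Against it here: A7 needs bromine at 5D between two aryloxy groups, on a ring whose other open position 3D is activated to the same degree. The dioxin would have to be built before the furan, which gives up the control that 9 provides (phenol at 1D directing bromine to 6D with the furan already in place). Oxidative addition into a C–Br bond with two ortho aryloxy groups is slow.
- Comparison: ring E is closed at carbon here and at oxygen (step 4) in the chosen plan. Step economy is about equal. The electron-rich rings A and F are present throughout here and only at the end in the chosen plan.

Key step: step 11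

Assumption: 1, 3, 5 and 14 are bought as catalogue compounds.

Step 1
Reactants: 1 2-fluoro-4,6-dimethoxybenzaldehyde
Product: 2 2-fluoro-4,6-dimethoxybenzene-1,3-dicarbaldehyde
Conditions: Cl2CHOMe (3 equiv), TiCl4 (4 equiv), CH2Cl2, 0 °C to 40 °C; then ice-cold aq. HCl
Reagents that add atoms: dichloromethyl methyl ether, COC(Cl)Cl; water, O
Why: Rieche formylation; the position beside fluorine (C3, ortho to one methoxy group and para to the other) should be attacked in preference to C5, which lies between two methoxy groups and is the least reactive site of a resorcinol dimethyl ether, and hydrolysis of the α-chloro ether gives the aldehyde.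

Step 2
Reactants: 3 4-(benzyloxy)-3-methoxyphenol
Product: 4 4-(benzyloxy)-2-bromo-5-methoxyphenol
Conditions: NBS (1.0 equiv), CH2Cl2, −20 to 0 °C
Reagents that add atoms: N-bromosuccinimide, O=C1CCC(=O)N1Br
Why: Electrophilic aromatic bromination; the carbon ortho to the hydroxyl and para to the methoxy group is the most activated open position, whereas the other ortho carbon lies between two oxygen substituents.

Step 3
Reactants: 4 4-(benzyloxy)-2-bromo-5-methoxyphenol; 5 (2-fluoro-6-methoxyphenyl)boronic acid (1.6 equiv)
Product: 6 5-(benzyloxy)-2'-fluoro-4,6'-dimethoxy-[1,1'-biphenyl]-2-ol
Conditions: Pd(OAc)2 (3 mol%), SPhos (6 mol%), K3PO4 (3 equiv), toluene/H2O 10:1, 80 °C, argon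
Reagents that add atoms: none
Why: Suzuki–Miyaura coupling; SPhos-ligated zerovalent palladium couples hindered partners fast enough to compete with protodeboronation of the 2,6-disubstituted boronic acid, the excess of 5 covers the loss, and the free phenol is tolerated as its phenoxide.

Step 4
Reactants: 6 5-(benzyloxy)-2'-fluoro-4,6'-dimethoxy-[1,1'-biphenyl]-2-ol
Product: 7 8-(benzyloxy)-1,7-dimethoxydibenzo[b,d]furan
Conditions: K2CO3 (2 equiv), NMP, 150 °C
Reagents that add atoms: none
Why: Intramolecular nucleophilic aromatic substitution; the phenoxide displaces the ortho' fluoride and closes the five-membered furan ring, a cyclisation known for 2'-fluorobiphenyl-2-ols without further activation, and the benzyl ether is inert to carbonate.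

Step 5
Reactants: 7 8-(benzyloxy)-1,7-dimethoxydibenzo[b,d]furan
Product: 8 1,7-dimethoxydibenzo[b,d]furan-8-ol
Conditions: H2 (1 atm), Pd/C (10% palladium on carbon), EtOAc/MeOH, rt
Reagents that add atoms: none
Why: Hydrogenolysis of the benzyl ether; no halogen is present at this stage and the methyl ethers and the furan are untouched.

Step 6
Reactants: 8 1,7-dimethoxydibenzo[b,d]furan-8-ol
Product: 9 9-bromo-1,7-dimethoxydibenzo[b,d]furan-8-ol
Conditions: NBS (1.0 equiv), i-Pr2NH (10 mol%), CH2Cl2, −78 to 0 °C
Reagents that add atoms: N-bromosuccinimide, O=C1CCC(=O)N1Br
Why: Amine-mediated ortho-bromination of a phenol; the N-bromoamine delivers bromine through the hydrogen-bonded phenol to its ortho carbon, and C9 (position 6D) is the only open ortho position because the other bears the methoxy group and the para carbon is a ring-fusion carbon.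

Step 7
Reactants: 9 9-bromo-1,7-dimethoxydibenzo[b,d]furan-8-ol; 2 2-fluoro-4,6-dimethoxybenzene-1,3-dicarbaldehyde
Product: 10 2-[(9-bromo-1,7-dimethoxydibenzo[b,d]furan-8-yl)oxy]-4,6-dimethoxybenzene-1,3-dicarbaldehyde
Conditions: Cs2CO3 (1.5 equiv), DMF, 70 °C
Reagents that add atoms: none
Why: Nucleophilic aromatic substitution; the fluoride of 2 is flanked by two formyl groups that both take up the charge of the Meisenheimer intermediate, this reaction type tolerates four ortho substituents around the new ether, and the symmetry of 2 allows one product only.

Step 8
Reactants: 10 2-[(9-bromo-1,7-dimethoxydibenzo[b,d]furan-8-yl)oxy]-4,6-dimethoxybenzene-1,3-dicarbaldehyde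
Product: 12 2-[(9-bromo-1,7-dimethoxydibenzo[b,d]furan-8-yl)oxy]-4,6-dimethoxybenzene-1,3-diol, via bis(formate) ester 11 (not isolated)
Conditions: mCPBA (2.6 equiv), CH2Cl2, 0 °C to rt; then Et3N, MeOH, rt, argon
Reagents that add atoms: 3-chloroperoxybenzoic acid, OOC(=O)c1cccc(Cl)c1
Why: Double Baeyer–Villiger (Dakin-type) oxidation; the oxygen-rich aryl group migrates in preference to hydrogen to give the aryl formates, which protect the new phenols from further oxidation until mild methanolysis releases them.

Step 9
Reactants: 12 2-[(9-bromo-1,7-dimethoxydibenzo[b,d]furan-8-yl)oxy]-4,6-dimethoxybenzene-1,3-diol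
Product: 13 pentacyclic phenol of rings B to F (benzofuro-fused dibenzo-1,4-dioxin) with OH at 1B and OMe at 2B, 4B, 2D and 5F
Conditions: CuI (10 mol%), picolinic acid (20 mol%), K3PO4 (2 equiv), DMSO, 100 °C, argon
Reagents that add atoms: none
Why: Intramolecular Ullmann ether synthesis closing the six-membered dioxin ring; the two hydroxyls of 12 are equivalent by symmetry, so either gives 13, and the orientation of the dioxin is fixed by the bromine at 6D.

Step 10
Reactants: 13 pentacyclic phenol of rings B to F with OH at 1B; 14 1-iodo-3-methoxybenzene
Product: 15 dideoxy pentamethyl ether (3-methoxyphenoxy group on the 1B oxygen, ring A with OMe at 3A only, ring F with OMe at 5F only)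
Conditions: CuI (10 mol%), picolinic acid (20 mol%), K3PO4 (2 equiv), DMSO, 90 °C, argon
Reagents that add atoms: none
Why: Ullmann diaryl ether synthesis; the picolinic acid system is suited to ortho-disubstituted phenols with unhindered aryl iodides, and no other nucleophile or halide is left in 13.

Step 11
Reactants: 15 dideoxy pentamethyl ether
Product: 17 pentamethyl ether of the target with free hydroxyls at 5A and 3F, via bis(pinacolboronate) 16 (not isolated)
Conditions: [Ir(OMe)(cod)]2 (3 mol%), dtbpy (6 mol%), B2pin2 (2.5 equiv), THF, 80 °C, sealed tube; then aq. NaOH, 30% H2O2, THF, 0 °C to rt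
Reagents that add atoms: bis(pinacolato)diboron, CC1(C)OB(OC1(C)C)B1OC(C)(C)C(C)(C)O1 (boryl groups of 16); hydrogen peroxide, OO (hydroxyl oxygens of 17)
Why: Iridium-catalysed aromatic C–H borylation and oxidation of the aryl boronates, the known way from 1,3-disubstituted arenes to 3,5-disubstituted phenols. [Ir(OMe)(cod)]2, dtbpy and B2pin2 form a trivalent iridium tris(boryl) complex that cleaves an aryl C–H bond through a crowded transition state and releases the aryl boronate by C–B reductive elimination; hydroperoxide then adds to boron and the aryl group migrates from boron to oxygen at the same carbon. No ring is closed and no stereocentre is formed. The selectivity needed is 5A and 3F over the seven other aryl C–H bonds (2A, 4A, 6A, 3B, 3D, 2F, 4F), and it comes from the substrate: only 5A–H and 3F–H have a C–H on both sides, 3B–H and 3D–H lie between two oxygens, and the others sit beside a methoxy or aryloxy group. The one weakly shielded competitor is 2F–H beside the furan oxygen; the 5F methoxy group, a strong donor para to 2F–H, lowers its reactivity, 3F–H is meta to two oxygens, and the bulky boryl and bipyridine ligands add the steric bias. Methyl ethers are the only protecting groups, so no protecting group offers an unhindered C–H. Position 5A should react first, and the excess of B2pin2 and the reaction time serve ring F.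

Step 12
Reactants: 17 pentamethyl ether of the target with free hydroxyls at 5A and 3F
Product: 18 target heptaphenol CNP0256302.0 (OH at 3A, 5A, 2B, 4B, 2D, 3F and 5F)
Conditions: BBr3 (12 equiv), CH2Cl2, −78 °C to rt; then H2O, 0 °C; work-up and reversed-phase purification under argon
Reagents that add atoms: none
Why: Lewis-acid cleavage of aryl methyl ethers; bromide attacks the methyl group of each boron-complexed ether, while the diaryl ether, dioxin and furan C–O bonds have no alkyl carbon to attack and stay intact.

Compound list

1 | 2-fluoro-4,6-dimethoxybenzaldehyde | COc1cc(F)c(C=O)c(OC)c1 | starting material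
2 | 2-fluoro-4,6-dimethoxybenzene-1,3-dicarbaldehyde | COc1cc(OC)c(C=O)c(F)c1C=O | intermediate
3 | 4-(benzyloxy)-3-methoxyphenol | COc1cc(O)ccc1OCc1ccccc1 | starting material
4 | 4-(benzyloxy)-2-bromo-5-methoxyphenol | COc1cc(O)c(Br)cc1OCc1ccccc1 | intermediate
5 | (2-fluoro-6-methoxyphenyl)boronic acid | COc1cccc(F)c1B(O)O | starting material
6 | 5-(benzyloxy)-2'-fluoro-4,6'-dimethoxy-[1,1'-biphenyl]-2-ol | COc1cc(O)c(cc1OCc1ccccc1)-c1c(F)cccc1OC | intermediate
7 | 8-(benzyloxy)-1,7-dimethoxydibenzo[b,d]furan | COc1cc2oc3cccc(OC)c3c2cc1OCc1ccccc1 | intermediate
8 | 1,7-dimethoxydibenzo[b,d]furan-8-ol | COc1cc2oc3cccc(OC)c3c2cc1O | intermediate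
9 | 9-bromo-1,7-dimethoxydibenzo[b,d]furan-8-ol | COc1cc2oc3cccc(OC)c3c2c(Br)c1O | intermediate
10 | 2-[(9-bromo-1,7-dimethoxydibenzo[b,d]furan-8-yl)oxy]-4,6-dimethoxybenzene-1,3-dicarbaldehyde | COc1cc(OC)c(C=O)c(Oc2c(OC)cc3oc4cccc(OC)c4c3c2Br)c1C=O | intermediate
11 | 2-[(9-bromo-1,7-dimethoxydibenzo[b,d]furan-8-yl)oxy]-4,6-dimethoxy-1,3-phenylene diformate (formed in the flask, not isolated) | COc1cc(OC)c(OC=O)c(Oc2c(OC)cc3oc4cccc(OC)c4c3c2Br)c1OC=O | intermediate
12 | 2-[(9-bromo-1,7-dimethoxydibenzo[b,d]furan-8-yl)oxy]-4,6-dimethoxybenzene-1,3-diol | COc1cc(OC)c(O)c(Oc2c(OC)cc3oc4cccc(OC)c4c3c2Br)c1O | intermediate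
13 | pentacyclic phenol of rings B to F (benzofuro-fused dibenzo-1,4-dioxin) with OH at 1B and OMe at 2B, 4B, 2D and 5F | Oc1c(OC)cc(OC)c2c1Oc1c(OC)cc3oc4cccc(OC)c4c3c1O2 | intermediate
14 | 1-iodo-3-methoxybenzene | COc1cccc(I)c1 | starting material
15 | dideoxy pentamethyl ether (3-methoxyphenoxy at 1B; OMe at 2B, 4B, 2D and 5F; C–H at 5A and 3F) | COc1cccc(Oc2c(OC)cc(OC)c3c2Oc2c(OC)cc4oc5cccc(OC)c5c4c2O3)c1 | intermediate
16 | bis(pinacolboronate) of the dideoxy pentamethyl ether, boryl groups at 5A and 3F (formed in the flask, not isolated) | COc1cc(B2OC(C)(C)C(C)(C)O2)cc(Oc2c(OC)cc(OC)c3c2Oc2c(OC)cc4oc5cc(B6OC(C)(C)C(C)(C)O6)cc(OC)c5c4c2O3)c1 | intermediate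
17 | pentamethyl ether of the target with free OH at 5A and 3F | COc1cc(O)cc(Oc2c(OC)cc(OC)c3c2Oc2c(OC)cc4oc5cc(O)cc(OC)c5c4c2O3)c1 | intermediate
18 | CNP0256302.0, heptaphenol (OH at 3A, 5A, 2B, 4B, 2D, 3F and 5F) | Oc1cc(O)cc(Oc2c(O)cc(O)c3c2Oc2c(O)cc4oc5cc(O)cc(O)c5c4c2O3)c1 | target

Total step count: 12. Longest linear sequence: 11 steps (steps 2 to 12, from 3 to 18); the second branch is step 1 and joins at step 7.

Steps least certain to work

Step 11 (key step). The most likely failure is borylation of ring F at 2F in competition with 3F. An ortho oxygen tied back in a five-membered ring gives almost no steric protection and makes that C–H the most acidic one of ring F, as in the known preference of benzofurans and benzodioxoles for borylation beside oxygen. The para methoxy group at 5F works against this, but it may not be enough. Ring A is not in doubt. Fallback: starting from 15, the two C–H bonds would be silylated instead of borylated, with HSiMe(OSiMe3)2, [Ir(OMe)(cod)]2, 2,4,7-trimethyl-1,10-phenanthroline and cyclohexene as hydrogen acceptor in THF at 100 °C. This reaction is known to respond more strictly to steric hindrance than borylation and to avoid C–H bonds beside even small substituents. It would give the bis(silyl) compound F1. Tamao–Fleming oxidation (aq. H2O2, KHCO3, n-Bu4NF, THF/MeOH) would then turn both C–Si bonds into C–OH and return to the route at 17.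

Step 1. Two processes can go wrong. Formylation may go at C5 between the two methoxy groups, because the fluorine beside C3 deactivates that position inductively. The second formylation may also stall, because the first formyl group, complexed to TiCl4, deactivates the ring. Fallback: starting from 1, the aldehyde would be protected with ethane-1,2-diol (TsOH, toluene, reflux) as the dioxolane 2-(2-fluoro-4,6-dimethoxyphenyl)-1,3-dioxolane F2. Deprotonation with lithium 2,2,6,6-tetramethylpiperidide in THF at −78 °C is governed by acidity and not by arene nucleophilicity, so it should take the C–H flanked by fluorine and methoxy. Quenching with DMF would give 3-(1,3-dioxolan-2-yl)-2-fluoro-4,6-dimethoxybenzaldehyde F3, and aqueous HCl would remove the acetal and return to the route at 2.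

Step 6. Bromination may occur at other electron-rich carbons (3D, or the ring F positions ortho and para to the methoxy group, which are also activated by the furan oxygen), or the para-alkoxyphenol may be oxidised, because the wanted position lies in the crowded bay of the dibenzofuran. Fallback: starting from 8, the phenol would be converted with ClC(O)NEt2 and K2CO3 into 1,7-dimethoxydibenzo[b,d]furan-8-yl diethylcarbamate F4. Directed ortho-metalation (s-BuLi, TMEDA, THF, −78 °C) is steered by the carbamate, the strongest directing group present, to C9, its only free ortho position. The low temperature holds back the anionic Fries shift, and quenching with BrCl2C–CCl2Br would give 9-bromo-1,7-dimethoxydibenzo[b,d]furan-8-yl diethylcarbamate F5. Hydrolysis with KOH in ethanol at reflux would return to the route at 9.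

Step 9. The hindered bay bromide may react too slowly with copper, so that reduction of the C–Br bond or oxidative decay of the electron-rich diol takes over. Fallback: starting from 12, the same C–O bond would be closed by palladium instead of copper (Pd(OAc)2, t-BuXPhos, K3PO4, toluene, 100 °C). The mechanism is different: zerovalent palladium inserts into the hindered C–Br bond, and the C–O bond forms by reductive elimination from an aryl(aryloxy) complex of divalent palladium, a step that bulky biaryl phosphines accelerate. This returns to the route at 13 and makes no new compound (entry F0).

## Further compounds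

F1 | step 11 | bis[methylbis(trimethylsiloxy)silyl] derivative of the dideoxy pentamethyl ether, silyl groups at 5A and 3F | COc1cc([Si](C)(O[Si](C)(C)C)O[Si](C)(C)C)cc(Oc2c(OC)cc(OC)c3c2Oc2c(OC)cc4oc5cc([Si](C)(O[Si](C)(C)C)O[Si](C)(C)C)cc(OC)c5c4c2O3)c1
F2 | step 1 | 2-(2-fluoro-4,6-dimethoxyphenyl)-1,3-dioxolane | COc1cc(F)c(C2OCCO2)c(OC)c1
F3 | step 1 | 3-(1,3-dioxolan-2-yl)-2-fluoro-4,6-dimethoxybenzaldehyde | COc1cc(OC)c(C2OCCO2)c(F)c1C=O
F4 | step 6 | 1,7-dimethoxydibenzo[b,d]furan-8-yl diethylcarbamate | CCN(CC)C(=O)Oc1cc2c(cc1OC)oc1cccc(OC)c12
F5 | step 6 | 9-bromo-1,7-dimethoxydibenzo[b,d]furan-8-yl diethylcarbamate | CCN(CC)C(=O)Oc1c(Br)c2c(cc1OC)oc1cccc(OC)c12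
F0 | step 9 | none | none
A1 | alternative 1 | ring B hydroquinone with OEt at 4B, OH at 2B and 5B, 3,5-dimethoxyphenoxy at 1B and (9-bromo-1,3,7-trimethoxydibenzofuran-8-yl)oxy at 6B | CCOc1cc(O)c(Oc2cc(OC)cc(OC)c2)c(Oc2c(OC)cc3oc4cc(OC)cc(OC)c4c3c2Br)c1O
A2 | alternative 1 | racemic 3-[(9-bromo-1,3,7-trimethoxydibenzofuran-8-yl)oxy]-2-(3,5-dimethoxyphenoxy)-4-(1-ethoxyvinyl)-4-hydroxycyclobut-2-en-1-one | CCOC(=C)C1(O)C(Oc2c(OC)cc3oc4cc(OC)cc(OC)c4c3c2Br)=C(Oc2cc(OC)cc(OC)c2)C1=O
A3 | alternative 2 | hexamethyl ether of the target with free OH at 5F | COc1cc(OC)cc(Oc2c(OC)cc(OC)c3c2Oc2c(OC)cc4oc5cc(OC)cc(O)c5c4c2O3)c1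
A4 | alternative 2 | pentacycle of rings A to E with a 3-nitrofuran fused to ring D (3,5-dimethoxyphenoxy at 1B; OMe at 2B, 4B and 2D) | COc1cc(OC)cc(Oc2c(OC)cc(OC)c3c2Oc2c(OC)cc4occ([N+](=O)[O-])c4c2O3)c1
A5 | alternative 2 | (E)-1,3-dimethoxy-1-(trimethylsilyloxy)buta-1,3-diene | C=C(OC)/C=C(/O[Si](C)(C)C)OC
A6 | alternative 3 | heptamethyl ether of the target | COc1cc(OC)cc(Oc2c(OC)cc(OC)c3c2Oc2c(OC)cc4oc5cc(OC)cc(OC)c5c4c2O3)c1
A7 | alternative 3 | dibenzo-1,4-dioxin with 3,5-dimethoxyphenoxy at 1B and at 4D, Br at 5D, OMe at 2B, 4B and 2D | COc1cc(OC)cc(Oc2c(OC)cc(OC)c3c2Oc2c(OC)cc(Oc4cc(OC)cc(OC)c4)c(Br)c2O3)c1
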